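## Retrosynthetic overview

1. The (5E)-ylidene butenolide is unmasked last from a 2,3,4-trisubstituted furan by singlet oxygen and then dehydration. The ring allows only the 5E alkene, and both CH2OH groups travel as TBDPS ethers.
2. The 3(2H)-furanone comes from a transannular 5-endo-dig cycloisomerisation of a ten-membered γ-hydroxy ynone (C4-OH onto C1).
3. The key disconnection is C2–C3. The ten-membered carbocycle is closed by an intramolecular Nozaki–Hiyama–Kishi reaction of an iodoalkyne with a non-enolisable α-silyloxy aldehyde.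
4. The open chain divides into three fragments:
   - fragment 1: a 3-iodofuran (C3–C7, C11–C13), with C4 set by Sharpless epoxidation;
   - fragment 2: an alkynyl Weinreb amide (C8–C10, C1, C2), with C10 set by Evans alkylation;
   - fragment 3: silylated 2-(hydroxymethyl)acrylic acid.

   C7–C8 is made by furyllithium acylation and C8 is set by CBS reduction.
5. Ring order: furan, ten-membered carbocycle, 3(2H)-furanone, butenolide.

**Assumption and notation.**
- Germacranolide numbering is used: C1 enol-ether carbon, C2 =CH, C3 ketone, C4 quaternary C(Me)O, C5=C6, C7, C8 acyloxy carbon, C9 CH2, C10 CHMe, C11–C13 lactone carbons (C12 is C=O, C13 is CH2OH).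
- The target is (4S,5E,8S,10S).
- Centres that are destroyed later (C11 in 11, C3 in 36, C6 and C12 in 40–42) form as mixtures and are left undefined.
- TES = triethylsilyl, TMS = trimethylsilyl, TBDPS = tert-butyldiphenylsilyl.

## Fragment 1

**Step 1**
Reactants: 1 2-methylprop-2-en-1-ol
Product: 2 (R)-(2-methyloxiran-2-yl)methanol
Conditions: Ti(OiPr)4 (5 mol %), D-(−)-diisopropyl tartrate (6 mol %), cumene hydroperoxide, 4 Å molecular sieves, CH2Cl2, −20 °C
Reagents that add atoms: cumene hydroperoxide, CC(C)(OO)c1ccccc1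
Why: Sharpless asymmetric epoxidation, in which the allylic alcohol binds the titanium tartrate complex and the D-(−)-tartrate directs oxygen transfer to the face that gives the R epoxide (about 90–95 % ee), fixing the future C4.

**Step 2**
Reactants: 2 (R)-(2-methyloxiran-2-yl)methanol; 3 lithium acetylide–ethylenediamine complex LiC≡CH·H2NCH2CH2NH2
Product: 4 (S)-2-methylpent-4-yne-1,2-diol
Conditions: 3 (2.5 equiv), DMSO, 0 °C → rt; H2O
Reagents that add atoms: none
Why: SN2 epoxide opening at the unhindered CH2 leaves the C–O bond of the quaternary centre intact (the Payne rearrangement of this substrate is degenerate), so C4 is retained and only its descriptor changes to S.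

**Step 3**
Reactants: 4 (S)-2-methylpent-4-yne-1,2-diol
Product: 5 (S)-2-methyl-1,2-bis(triethylsilyloxy)pent-4-yne
Conditions: Et3SiOTf (2.4 equiv), 2,6-lutidine, CH2Cl2, −78 → 0 °C
Reagents that add atoms: triethylsilyl triflate, CC[Si](CC)(CC)OS(=O)(=O)C(F)(F)F
Why: O-silylation with the reactive triflate covers the tertiary as well as the primary alcohol and provides a primary TES ether that can later be oxidised directly.

**Step 4**
Reactants: 6 1,3-dihydroxyacetone
Product: 7 1,3-bis(trimethylsilyloxy)propan-2-one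
Conditions: Me3SiCl, Et3N, DMF, 0 °C → rt
Reagents that add atoms: chlorotrimethylsilane, C[Si](C)(C)Cl
Why: Simple O-silylation cracks the commercial dimer and gives a non-protic ketone whose TMS groups are far more labile than TES.

**Step 5**
Reactants: 5 (S)-2-methyl-1,2-bis(triethylsilyloxy)pent-4-yne; 7 1,3-bis(trimethylsilyloxy)propan-2-one
Product: 10 (S)-2-(hydroxymethyl)-6-methyl-6,7-bis(triethylsilyloxy)hept-3-yne-1,2-diol, via lithium acetylide 8 (not isolated), via bis-TMS adduct 9 (not isolated)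
Conditions: n-BuLi, THF, −78 °C; 7, −78 → −30 °C; H2O; then K2CO3 (0.2 equiv), MeOH, 0 °C, 20 min
Reagents that add atoms: none
Why: 1,2-Addition of a lithium acetylide to a ketone followed by base-catalysed methanolysis, in which the unhindered TMS ethers are cleaved much faster than the neopentyl and tertiary TES ethers.

**Step 6**
Reactants: 10 (S)-2-(hydroxymethyl)-6-methyl-6,7-bis(triethylsilyloxy)hept-3-yne-1,2-diol
Product: 12 {4-iodo-5-[(S)-2-methyl-2,3-bis(triethylsilyloxy)propyl]furan-3-yl}methanol, via iododihydrofuran 11 (not isolated)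
Conditions: I2 (3 equiv), NaHCO3 (3 equiv), MeCN, 0 °C → rt, dark
Reagents that add atoms: iodine, II
Why: 5-endo-dig iodocyclisation of a 3-alkyne-1,2-diol (either equivalent CH2OH attacks C6, iodine ends on C7) followed by spontaneous dehydrative aromatisation gives the β-iodofuran with the full C6/C7/C11 substitution pattern.

**Step 7**
Reactants: 12 {4-iodo-5-[(S)-2-methyl-2,3-bis(triethylsilyloxy)propyl]furan-3-yl}methanol
Product: 13 TBDPS ether of 12 (fragment 1)
Conditions: t-BuPh2SiCl, imidazole, CH2Cl2, rt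
Reagents that add atoms: tert-butylchlorodiphenylsilane, CC(C)(C)[Si](Cl)(c1ccccc1)c1ccccc1
Why: Silylation of the only free hydroxyl puts an acid- and HF-resistant group on C13-OH, which outlasts all later TES manipulations.

## Fragment 2

**Step 8**
Reactants: 14 (R)-4-benzyl-3-propionyl-1,3-oxazolidin-2-one; 15 tert-butyl bromoacetate
Product: 17 tert-butyl (3S)-4-[(4R)-4-benzyl-2-oxo-1,3-oxazolidin-3-yl]-3-methyl-4-oxobutanoate, via sodium enolate 16 (not isolated)
Conditions: NaN(SiMe3)2, THF, −78 °C; 15, −78 → −40 °C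
Reagents that add atoms: none
Why: Evans asymmetric alkylation, in which the chelated Z-enolate is attacked on the face opposite the benzyl group, so the R auxiliary sets the methyl-bearing centre (C10) as S with dr above 95:5.

**Step 9**
Reactants: 17 tert-butyl (3S)-4-[(4R)-4-benzyl-2-oxo-1,3-oxazolidin-3-yl]-3-methyl-4-oxobutanoate
Product: 19 (4S)-4-methyloxolan-2-one, via hydroxy ester 18 (not isolated)
Conditions: LiBH4, MeOH (1 equiv), Et2O, 0 °C; work-up; then CF3CO2H, CH2Cl2, rt
Reagents that add atoms: none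
Why: Chemoselective borohydride reduction of the activated imide spares the tert-butyl ester, and acid-promoted lactonisation then differentiates C1 from C8 without touching C10.

**Step 10**
Reactants: 19 (4S)-4-methyloxolan-2-one
Product: 20 (3S)-4-hydroxy-N-methoxy-N,3-dimethylbutanamide
Conditions: MeNH(OMe)·HCl, i-PrMgCl, THF, −20 → 0 °C
Reagents that add atoms: N,O-dimethylhydroxylamine hydrochloride, CNOC.Cl
Why: Weinreb aminolysis of the lactone by the magnesium amide opens the ring irreversibly at low temperature and frees C1-OH for oxidation.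

**Step 11**
Reactants: 20 (3S)-4-hydroxy-N-methoxy-N,3-dimethylbutanamide
Product: 21 (3S)-N-methoxy-N,3-dimethyl-4-oxobutanamide
Conditions: Dess–Martin periodinane, NaHCO3, CH2Cl2, 0 °C → rt
Reagents that add atoms: none
Why: Buffered Dess–Martin oxidation is near-neutral, which prevents both relactonisation and epimerisation of the α-methyl aldehyde.

**Step 12**
Reactants: 21 (3S)-N-methoxy-N,3-dimethyl-4-oxobutanamide
Product: 22 (3S)-N-methoxy-N,3-dimethylpent-4-ynamide
Conditions: MeC(O)C(N2)P(O)(OMe)2, K2CO3, MeOH, 0 °C → rt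
Reagents that add atoms: dimethyl (1-diazo-2-oxopropyl)phosphonate, COP(=O)(OC)C(=[N+]=[N-])C(C)=O
Why: Ohira–Bestmann (Seyferth–Gilbert) homologation adds C2 under conditions mild enough to keep α-branched aldehydes configurationally intact.

**Step 13**
Reactants: 22 (3S)-N-methoxy-N,3-dimethylpent-4-ynamide
Product: 23 (3S)-N-methoxy-N,3-dimethyl-5-(trimethylsilyl)pent-4-ynamide (fragment 2)
Conditions: Me3SiOTf, Et3N, Zn(OTf)2 (10 mol %), CH2Cl2, rt
Reagents that add atoms: trimethylsilyl triflate, C[Si](C)(C)OS(=O)(=O)C(F)(F)F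
Why: Zinc-acetylide-mediated C-silylation masks the acidic alkyne C–H without a strong base that would attack or enolise the Weinreb amide.

## Fragment 3

**Step 14**
Reactants: 24 methyl acrylate
Product: 25 methyl 2-(hydroxymethyl)prop-2-enoate
Conditions: aq. CH2O, DABCO, 1,4-dioxane–H2O, rt
Reagents that add atoms: formaldehyde, C=O
Why: The Morita–Baylis–Hillman reaction of an unsubstituted acrylate with formaldehyde is fast in aqueous dioxane and gives the α-hydroxymethyl acrylate directly.

**Step 15**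
Reactants: 25 methyl 2-(hydroxymethyl)prop-2-enoate
Product: 26 methyl 2-[(tert-butyldiphenylsilyloxy)methyl]prop-2-enoate
Conditions: t-BuPh2SiCl, imidazole, DMF, rt
Reagents that add atoms: tert-butylchlorodiphenylsilane, CC(C)(C)[Si](Cl)(c1ccccc1)c1ccccc1
Why: Standard silylation of a primary allylic alcohol uses the same group as on C13, so both fall in one final step.

**Step 16**
Reactants: 26 methyl 2-[(tert-butyldiphenylsilyloxy)methyl]prop-2-enoate
Product: 27 2-[(tert-butyldiphenylsilyloxy)methyl]prop-2-enoic acid (fragment 3)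
Conditions: LiOH, THF–H2O, 0 °C → rt; then 1 M HCl
Reagents that add atoms: lithium hydroxide, [Li+].[OH-]
Why: Saponification of the unhindered methyl ester outruns conjugate addition, and the TBDPS ether is stable to aqueous base.

## Fragment union, macrocyclisation and endgame

**Step 17**
Reactants: 13 TBDPS ether of 12 (fragment 1); 23 (3S)-N-methoxy-N,3-dimethyl-5-(trimethylsilyl)pent-4-ynamide (fragment 2)
Product: 29 (3S)-1-{4-[(tert-butyldiphenylsilyloxy)methyl]-2-[(2S)-2-methyl-2,3-bis(triethylsilyloxy)propyl]furan-3-yl}-3-methyl-5-(trimethylsilyl)pent-4-yn-1-one, via furyllithium 28 (not isolated)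
Conditions: n-BuLi, Et2O, −78 °C, 15 min; 23, −78 → −40 °C; H2O
Reagents that add atoms: none
Why: Iodine–lithium exchange is faster than any deprotonation, and at −78 °C the 3-furyllithium neither isomerises nor suffers silyl migration, so Weinreb ketone synthesis forms C7–C8 and stops at the ketone.

**Step 18**
Reactants: 29 TMS-alkynyl furyl ketone
Product: 30 (3S)-1-{4-[(tert-butyldiphenylsilyloxy)methyl]-2-[(2S)-2-methyl-2,3-bis(triethylsilyloxy)propyl]furan-3-yl}-5-iodo-3-methylpent-4-yn-1-one
Conditions: N-iodosuccinimide, AgNO3 (20 mol %), DMF, rt, dark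
Reagents that add atoms: N-iodosuccinimide, O=C1CCC(=O)N1I
Why: Silver-catalysed iododesilylation goes through a silver acetylide and is done at the ketone stage, where the 3-acyl group deactivates the furan towards electrophilic iodination.

**Step 19**
Reactants: 30 iodoalkynyl furyl ketone
Product: 31 (1S,3S)-1-{4-[(tert-butyldiphenylsilyloxy)methyl]-2-[(2S)-2-methyl-2,3-bis(triethylsilyloxy)propyl]furan-3-yl}-5-iodo-3-methylpent-4-yn-1-ol
Conditions: (R)-2-methyl-CBS-oxazaborolidine (0.5 equiv), catecholborane, toluene, −78 → −40 °C; MeOH, aq. NaHCO3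
Reagents that add atoms: none
Why: Corey–Bakshi–Shibata reduction, in which the doubly flanked furyl group is the large and CH2R the small substituent, so the R catalyst delivers hydride to give 8S, while catecholborane at low temperature leaves the iodoalkyne alone.

**Step 20**
Reactants: 31 (8S)-alcohol; 27 2-[(tert-butyldiphenylsilyloxy)methyl]prop-2-enoic acid (fragment 3)
Product: 33 (1S,3S)-1-{4-[(tert-butyldiphenylsilyloxy)methyl]-2-[(2S)-2-methyl-2,3-bis(triethylsilyloxy)propyl]furan-3-yl}-5-iodo-3-methylpent-4-yn-1-yl 2-[(tert-butyldiphenylsilyloxy)methyl]prop-2-enoate, via mixed anhydride 32 (not isolated)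
Conditions: 27, 2,4,6-Cl3C6H2COCl, Et3N, toluene, rt; then 31, DMAP, 0 °C → rt
Reagents that add atoms: none
Why: Yamaguchi esterification acylates the hindered secondary alcohol under basic conditions without breaking the C8–O bond (8S retained), and the final ester also protects C8-OH from adding to the later ynone.

**Step 21**
Reactants: 33 bis-TES ester
Product: 34 the ester 33 in which the furan C2 side chain has become (2S)-2-methyl-3-oxo-2-(triethylsilyloxy)propyl (C3 aldehyde)
Conditions: (COCl)2, DMSO, CH2Cl2, −78 → −40 °C; Et3N, −78 → 0 °C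
Reagents that add atoms: none
Why: Swern oxidation applied directly to a silyl ether, in which only the primary TES ether is exchanged by the chlorosulfonium salt and oxidised, while the tertiary TES and both TBDPS ethers remain and no protic acid reaches the ionisable C8 ester.

**Step 22**
Reactants: 34 iodoalkyne aldehyde
Product: 36 ten-membered propargylic alcohol (ring C1–C10; C1≡C2; C3-OH as epimer mixture; 4S C(Me)OTES; furan fused at C6–C7 bearing C13H2OTBDPS on C11; 8S acrylate ester; 10S methyl), via alkynylchromium dichloride 35 (not isolated)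
Conditions: CrCl2 (8 equiv), NiCl2 (1 mol % of the CrCl2), THF, rt, syringe-pump addition to 0.002 M
Reagents that add atoms: none
Why: Intramolecular Nozaki–Hiyama–Kishi macrocyclisation, in which two equivalents of divalent chromium turn the C–I bond into a trivalent alkynylchromium species. This species adds only to the non-enolisable aldehyde and tolerates the acrylate. The product is a cyclodec-1-en-6-yne type ring of modest strain, and its new C3 centre is erased in the next step.

**Step 23**
Reactants: 36 ten-membered propargylic alcohol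
Product: 37 ten-membered ynone (C3 ketone; 4S OTES; 8S; 10S)
Conditions: Dess–Martin periodinane, NaHCO3, CH2Cl2, 0 °C
Reagents that add atoms: none
Why: Buffered Dess–Martin oxidation converts both C3 epimers into one ynone without acid or nucleophile that could attack the furan, the C8 ester or the new Michael acceptor.

**Step 24**
Reactants: 37 ten-membered ynone
Product: 38 ten-membered γ-hydroxy ynone (free 4S tertiary OH)
Conditions: HF·pyridine, pyridine, THF, 0 °C
Reagents that add atoms: none
Why: Buffered fluoride desilylation removes TES far faster than the primary TBDPS ethers and is too weakly acidic to ionise the C8 ester.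

**Step 25**
Reactants: 38 ten-membered γ-hydroxy ynone
Product: 39 furan-fused 3(2H)-furanone macrocycle (1,4-oxygen bridge; C1=C2; C3 ketone; 4S,8S,10S)
Conditions: (4-CF3C6H4)3PAuCl (5 mol %), AgOTf (5 mol %), toluene, rt
Reagents that add atoms: none
Why: Cationic monovalent-gold π-activation of the ynone triggers 5-endo-dig attack of the adjacent C4-OH on C1 (cycloisomerisation of a γ-hydroxy alkynone to a 3(2H)-furanone), and no bond to C4 or C10 is broken.

**Step 26**
Reactants: 39 furan-fused 3(2H)-furanone macrocycle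
Product: 41 γ-hydroxybutenolide (C12 lactone carbonyl; C6 hemiketal as epimer mixture; C5 still CH2), via endoperoxide 40 (not isolated)
Conditions: O2, tetraphenylporphyrin (cat.), visible light, CH2Cl2, −78 °C; then i-Pr2NEt, −78 °C → rt
Reagents that add atoms: oxygen, O=O
Why: Singlet oxygen adds [4+2] only to the electron-rich furan, and base-induced Kornblum–DeLaMare fragmentation can remove only the single C12–H, so C12 becomes the carbonyl and C6 the hemiketal.

**Step 27**
Reactants: 41 γ-hydroxybutenolide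
Product: 43 bis-TBDPS ether of the target ((5E)-ylidene butenolide), via lactol acetate 42 (not isolated)
Conditions: Ac2O, Et3N, DMAP (cat.), CH2Cl2, 0 °C → rt
Reagents that add atoms: none
Why: Acetylation of the hemiketal and elimination through the stabilised acyloxocarbenium ion can lose only a C5 proton, and the medium ring forces C4 cis to C7, which is the 5E geometry.

**Step 28**
Reactants: 43 bis-TBDPS ether of the target
Product: 44 CNP0261115.1, (4S,5E,8S,10S)-target
Conditions: HF·pyridine (excess), THF, 0 °C → rt, polypropylene vessel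
Reagents that add atoms: none
Why: Non-basic fluoride desilylation frees both primary alcohols without conjugate addition, acyl migration or C10 epimerisation.

## Compound list

1 | 2-methylprop-2-en-1-ol | C=C(C)CO | starting material
2 | (R)-(2-methyloxiran-2-yl)methanol | C[C@@]1(CO)CO1 | intermediate
3 | lithium acetylide–ethylenediamine complex | [Li+].[C-]#C.NCCN | starting material
4 | (S)-2-methylpent-4-yne-1,2-diol | C#CC[C@](C)(O)CO | intermediate
5 | (S)-2-methyl-1,2-bis(triethylsilyloxy)pent-4-yne | C#CC[C@](C)(O[Si](CC)(CC)CC)CO[Si](CC)(CC)CC | intermediate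
6 | 1,3-dihydroxyacetone (sold as its dimer) | O=C(CO)CO | starting material
7 | 1,3-bis(trimethylsilyloxy)propan-2-one | C[Si](C)(C)OCC(=O)CO[Si](C)(C)C | intermediate
8 | lithium acetylide of 5 | [Li]C#CC[C@](C)(O[Si](CC)(CC)CC)CO[Si](CC)(CC)CC | intermediate
9 | (S)-6-methyl-6,7-bis(triethylsilyloxy)-1-(trimethylsilyloxy)-2-[(trimethylsilyloxy)methyl]hept-3-yn-2-ol | C[Si](C)(C)OCC(O)(CO[Si](C)(C)C)C#CC[C@](C)(O[Si](CC)(CC)CC)CO[Si](CC)(CC)CC | intermediate
10 | (S)-2-(hydroxymethyl)-6-methyl-6,7-bis(triethylsilyloxy)hept-3-yne-1,2-diol | OCC(O)(CO)C#CC[C@](C)(O[Si](CC)(CC)CC)CO[Si](CC)(CC)CC | intermediate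
11 | 3-(hydroxymethyl)-4-iodo-5-[(S)-2-methyl-2,3-bis(triethylsilyloxy)propyl]-2,3-dihydrofuran-3-ol | OCC1(O)COC(C[C@](C)(O[Si](CC)(CC)CC)CO[Si](CC)(CC)CC)=C1I | intermediate
12 | {4-iodo-5-[(S)-2-methyl-2,3-bis(triethylsilyloxy)propyl]furan-3-yl}methanol | OCc1coc(C[C@](C)(O[Si](CC)(CC)CC)CO[Si](CC)(CC)CC)c1I | intermediate
13 | TBDPS ether of 12 (fragment 1) | CC(C)(C)[Si](OCc1coc(C[C@](C)(O[Si](CC)(CC)CC)CO[Si](CC)(CC)CC)c1I)(c2ccccc2)c3ccccc3 | intermediate
14 | (R)-4-benzyl-3-propionyl-1,3-oxazolidin-2-one | CCC(=O)N1[C@H](Cc2ccccc2)COC1=O | starting material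
15 | tert-butyl bromoacetate | CC(C)(C)OC(=O)CBr | starting material
16 | sodium (Z)-enolate of 14 | C/C=C(\[O-])N1[C@H](Cc2ccccc2)COC1=O.[Na+] | intermediate
17 | tert-butyl (3S)-4-[(4R)-4-benzyl-2-oxo-1,3-oxazolidin-3-yl]-3-methyl-4-oxobutanoate | CC(C)(C)OC(=O)C[C@H](C)C(=O)N1[C@H](Cc2ccccc2)COC1=O | intermediate
18 | tert-butyl (3S)-4-hydroxy-3-methylbutanoate | CC(C)(C)OC(=O)C[C@H](C)CO | intermediate
19 | (4S)-4-methyloxolan-2-one | O=C1C[C@H](C)CO1 | intermediate
20 | (3S)-4-hydroxy-N-methoxy-N,3-dimethylbutanamide | CON(C)C(=O)C[C@H](C)CO | intermediate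
21 | (3S)-N-methoxy-N,3-dimethyl-4-oxobutanamide | CON(C)C(=O)C[C@H](C)C=O | intermediate
22 | (3S)-N-methoxy-N,3-dimethylpent-4-ynamide | CON(C)C(=O)C[C@H](C)C#C | intermediate
23 | (3S)-N-methoxy-N,3-dimethyl-5-(trimethylsilyl)pent-4-ynamide (fragment 2) | CON(C)C(=O)C[C@H](C)C#C[Si](C)(C)C | intermediate
24 | methyl acrylate | C=CC(=O)OC | starting material
25 | methyl 2-(hydroxymethyl)prop-2-enoate | C=C(CO)C(=O)OC | intermediate
26 | methyl 2-[(tert-butyldiphenylsilyloxy)methyl]prop-2-enoate | C=C(CO[Si](c1ccccc1)(c1ccccc1)C(C)(C)C)C(=O)OC | intermediate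
27 | 2-[(tert-butyldiphenylsilyloxy)methyl]prop-2-enoic acid (fragment 3) | C=C(CO[Si](c1ccccc1)(c1ccccc1)C(C)(C)C)C(=O)O | intermediate
28 | 3-furyllithium from 13 (Li on C7) | [Li]c1c(C[C@](C)(O[Si](CC)(CC)CC)CO[Si](CC)(CC)CC)occ1CO[Si](c4ccccc4)(c4ccccc4)C(C)(C)C | intermediate
29 | TMS-alkynyl furyl ketone (C8 ketone; 4S,10S) | C[Si](C)(C)C#C[C@@H](C)CC(=O)c1c(C[C@](C)(O[Si](CC)(CC)CC)CO[Si](CC)(CC)CC)occ1CO[Si](c4ccccc4)(c4ccccc4)C(C)(C)C | intermediate
30 | iodoalkynyl furyl ketone (4S,10S) | IC#C[C@@H](C)CC(=O)c1c(C[C@](C)(O[Si](CC)(CC)CC)CO[Si](CC)(CC)CC)occ1CO[Si](c4ccccc4)(c4ccccc4)C(C)(C)C | intermediate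
31 | (8S)-alcohol (4S,8S,10S) | IC#C[C@@H](C)C[C@H](O)c1c(C[C@](C)(O[Si](CC)(CC)CC)CO[Si](CC)(CC)CC)occ1CO[Si](c4ccccc4)(c4ccccc4)C(C)(C)C | intermediate
32 | mixed anhydride of 27 and 2,4,6-trichlorobenzoic acid | C=C(CO[Si](c1ccccc1)(c1ccccc1)C(C)(C)C)C(=O)OC(=O)c2c(Cl)cc(Cl)cc2Cl | intermediate
33 | C8 2-[(TBDPS-oxy)methyl]acrylate of 31 | IC#C[C@@H](C)C[C@H](OC(=O)C(=C)CO[Si](c5ccccc5)(c5ccccc5)C(C)(C)C)c1c(C[C@](C)(O[Si](CC)(CC)CC)CO[Si](CC)(CC)CC)occ1CO[Si](c4ccccc4)(c4ccccc4)C(C)(C)C | intermediate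
34 | iodoalkyne aldehyde (C3 CHO; C4 OTES) | IC#C[C@@H](C)C[C@H](OC(=O)C(=C)CO[Si](c5ccccc5)(c5ccccc5)C(C)(C)C)c1c(C[C@](C)(O[Si](CC)(CC)CC)C=O)occ1CO[Si](c4ccccc4)(c4ccccc4)C(C)(C)C | intermediate
35 | alkynylchromium dichloride from 34 | Cl[Cr](Cl)C#C[C@@H](C)C[C@H](OC(=O)C(=C)CO[Si](c5ccccc5)(c5ccccc5)C(C)(C)C)c1c(C[C@](C)(O[Si](CC)(CC)CC)C=O)occ1CO[Si](c4ccccc4)(c4ccccc4)C(C)(C)C | intermediate
36 | ten-membered propargylic alcohol (C3 epimers; 4S,8S,10S) | C=C(CO[Si](c5ccccc5)(c5ccccc5)C(C)(C)C)C(=O)O[C@H]1C[C@H](C)C#CC(O)[C@@](C)(O[Si](CC)(CC)CC)Cc2occ(CO[Si](c4ccccc4)(c4ccccc4)C(C)(C)C)c21 | intermediate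
37 | ten-membered ynone, C4 OTES | C=C(CO[Si](c5ccccc5)(c5ccccc5)C(C)(C)C)C(=O)O[C@H]1C[C@H](C)C#CC(=O)[C@@](C)(O[Si](CC)(CC)CC)Cc2occ(CO[Si](c4ccccc4)(c4ccccc4)C(C)(C)C)c21 | intermediate
38 | ten-membered γ-hydroxy ynone | C=C(CO[Si](c5ccccc5)(c5ccccc5)C(C)(C)C)C(=O)O[C@H]1C[C@H](C)C#CC(=O)[C@@](C)(O)Cc2occ(CO[Si](c4ccccc4)(c4ccccc4)C(C)(C)C)c21 | intermediate
39 | furan-fused 3(2H)-furanone macrocycle | C=C(CO[Si](c5ccccc5)(c5ccccc5)C(C)(C)C)C(=O)O[C@H]1C[C@H](C)C2=CC(=O)[C@](C)(Cc3occ(CO[Si](c4ccccc4)(c4ccccc4)C(C)(C)C)c31)O2 | intermediate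
40 | furan endoperoxide (C6,C12-epidioxide) | C=C(CO[Si](c5ccccc5)(c5ccccc5)C(C)(C)C)C(=O)O[C@H]1C[C@H](C)C2=CC(=O)[C@](C)(CC36OC(OO3)C(CO[Si](c4ccccc4)(c4ccccc4)C(C)(C)C)=C61)O2 | intermediate
41 | γ-hydroxybutenolide (C6 hemiketal) | C=C(CO[Si](c5ccccc5)(c5ccccc5)C(C)(C)C)C(=O)O[C@H]1C[C@H](C)C2=CC(=O)[C@](C)(CC3(O)OC(=O)C(CO[Si](c4ccccc4)(c4ccccc4)C(C)(C)C)=C31)O2 | intermediate
42 | C6 lactol acetate | C=C(CO[Si](c5ccccc5)(c5ccccc5)C(C)(C)C)C(=O)O[C@H]1C[C@H](C)C2=CC(=O)[C@](C)(CC3(OC(C)=O)OC(=O)C(CO[Si](c4ccccc4)(c4ccccc4)C(C)(C)C)=C31)O2 | intermediate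
43 | bis-TBDPS ether of the target | C=C(CO[Si](c5ccccc5)(c5ccccc5)C(C)(C)C)C(=O)O[C@H]1C[C@H](C)C2=CC(=O)[C@](C)(/C=C3/OC(=O)C(CO[Si](c4ccccc4)(c4ccccc4)C(C)(C)C)=C31)O2 | intermediate
44 | CNP0261115.1 | C=C(CO)C(=O)O[C@H]1C[C@H](C)C2=CC(=O)[C@](C)(/C=C3/OC(=O)C(CO)=C31)O2 | target

## Step count

- Total step count: 28.
- Longest linear sequence: 18 steps (1, 2, 3, 5, 6, 7, then 17–28). The branch 8–13 followed by 17–28 is equally long.

## The three steps most likely to fail

**Step 22 (closure of the ten-membered ring).** The aldehyde is neopentyl and a medium ring containing an alkyne may oligomerise instead of closing. The fallback sets out from 34 and comes back at 39.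
- The linear alkyne is given up before ring closure. Gold-catalysed hydration of the iodoalkyne ((XPhos)AuNTf2, H2O, 1,2-dichloroethane, rt) places oxygen on C1 and gives the α-iodomethyl ketone F1.
- A chromium Reformatsky-type macro-aldol (CrCl2, catalytic LiI, THF, high dilution) closes the same C2–C3 bond through a flexible sp3 chain and gives the macrocyclic β-hydroxy ketone F2.
- Dess–Martin oxidation gives the macrocyclic 1,3-diketone F3.
- HF·pyridine removes the C4 TES group. The freed alcohol then closes on the C1 carbonyl and loses water, giving 39 by classical cyclodehydration of an α'-hydroxy 1,3-diketone. C10 must be watched for epimerisation at the diketone stage.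

**Step 25 (gold cycloisomerisation next to a nucleophilic furan).** Transannular furan–alkyne chemistry could compete. The fallback sets out from 38 and comes back at 39.
- One equivalent of Et2NH in Et2O at 0 °C adds to the ynone far faster than to the α-substituted acrylate and gives the β-diethylamino enone F4 (alkene geometry not controlled).
- Brief treatment with AcOH–H2O–THF protonates it to the iminium form. The C4-OH then closes on this form in a 5-exo-trig manner, diethylamine is expelled, and the product is 39. No π-acid is present at any point.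

**Step 19 (CBS reduction of a doubly flanked furyl ketone).** The reduction may be slow or poorly selective. The fallback sets out from 30 and comes back at 33.
- Unselective reduction (NaBH4, THF–EtOH, 0 °C) gives 31 together with the (8R)-alcohol F5.
- The two are diastereomers, because C4 and C10 are fixed, and are separated on silica. Compound 31 goes on through step 20.
- F5 is esterified with 27 under Mitsunobu conditions (PPh3, DIAD, toluene, −20 °C) with inversion at C8, so both epimers converge on 33.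

## Further compounds

F1 | step 22 | α-iodomethyl ketone aldehyde (C1 ketone, C2H2I, C3 CHO; 4S,8S,10S) | ICC(=O)[C@@H](C)C[C@H](OC(=O)C(=C)CO[Si](c5ccccc5)(c5ccccc5)C(C)(C)C)c1c(C[C@](C)(O[Si](CC)(CC)CC)C=O)occ1CO[Si](c4ccccc4)(c4ccccc4)C(C)(C)C
F2 | step 22 | macrocyclic β-hydroxy ketone (C1 ketone, C3-OH epimers) | C=C(CO[Si](c5ccccc5)(c5ccccc5)C(C)(C)C)C(=O)O[C@H]1C[C@H](C)C(=O)CC(O)[C@@](C)(O[Si](CC)(CC)CC)Cc2occ(CO[Si](c4ccccc4)(c4ccccc4)C(C)(C)C)c21
F3 | step 22 | macrocyclic 1,3-diketone (C1 and C3 ketones, C4 OTES) | C=C(CO[Si](c5ccccc5)(c5ccccc5)C(C)(C)C)C(=O)O[C@H]1C[C@H](C)C(=O)CC(=O)[C@@](C)(O[Si](CC)(CC)CC)Cc2occ(CO[Si](c4ccccc4)(c4ccccc4)C(C)(C)C)c21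
F4 | step 25 | macrocyclic β-diethylamino enone (NEt2 on C1, free C4-OH) | C=C(CO[Si](c5ccccc5)(c5ccccc5)C(C)(C)C)C(=O)O[C@H]1C[C@H](C)C(N(CC)CC)=CC(=O)[C@@](C)(O)Cc2occ(CO[Si](c4ccccc4)(c4ccccc4)C(C)(C)C)c21
F5 | step 19 | (8R)-alcohol, C8 epimer of 31 | IC#C[C@@H](C)C[C@@H](O)c1c(C[C@](C)(O[Si](CC)(CC)CC)CO[Si](CC)(CC)CC)occ1CO[Si](c4ccccc4)(c4ccccc4)C(C)(C)C
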